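## Retrosynthetic overview

- **Numbering.** Ring: C1 (carbinol), C2, C3, C4 (Br, CH3), C5 (Cl), C6. Chain: C7 (=CH2), C8, C9 (carbinol), C10=C11. The descriptors are 1R,4S,5S,9S. C1–OH and C4–Br are cis, and C5–Cl is trans to both.
- **Late disconnections.** These are C7=CH2 (methylenation of a C7 ketone), C8–C9 (boron aldol with 3-methylbut-2-enal), C4–Br (opening of a C1–O–C4 bridge with retention) and C5–Cl/C4–O (transannular chloroetherification). They lead back to (R)-1-acetyl-4-methylcyclohex-3-en-1-ol.
- **Feature.** In the C4=C5 cyclohexene, the chain C7(=O)–C1(O)–C6–C5=C4 is a γ,δ-unsaturated α-oxy acid. Cutting C1–C6 and tying C4 to the carboxyl oxygen gives a 3-silyloxy-6-methyl-6-vinyl δ-lactone. Its C2–C3–C4(CH3)(vinyl)–O part is the carbinol end of (R)-linalool.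
- **Ring order.** The oxane (δ-lactone) ring comes first (steps 1–4). The cyclohexene follows by Ireland–Claisen ring contraction (step 8). A temporary 7-oxabicyclo[2.2.1]heptane is made in step 11 and reopened in step 12.

Key step: step 8

Assumption: commercial (−)-(R)-linalool of high enantiomeric purity is used, and its purity caps that of C1 because no later step upgrades it.
Assumption: with methyl ketones and enals, (+)-B-chlorodiisopinocampheylborane is taken to give the carbinol that is (S) when the priorities run OH > alkenyl > CH2C=O.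

## Route

Step 1
Reactants: 1 (R)-linalool
Product: 3 (5R)-5-ethenyl-5-methyloxolan-2-ol (lactol; anomer mixture), via secondary ozonide 2 (not isolated)
Conditions: O3 (1 equiv, Sudan Red 7B end point), CH2Cl2, −78 °C; then Me2S, −78 °C → rt
Reagents that add atoms: ozone, [O-][O+]=O
Why: Chemoselective ozonolysis, in which the electron-rich trisubstituted alkene takes up ozone far faster than the vinyl group next to the carbinol, after which the hydroxy aldehyde closes to the lactol without touching the stereocentre.

Step 2
Reactants: 3 (5R)-5-ethenyl-5-methyloxolan-2-ol; 4 (methoxymethyl)triphenylphosphonium chloride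
Product: 6 (3R)-7-methoxy-3-methylhepta-1,6-dien-3-ol (E/Z mixture), via phosphorus ylide 5 (not isolated)
Conditions: 4 (3 equiv), KOtBu, THF, 0 °C; then 3, 0 °C → rt
Reagents that add atoms: none
Why: Wittig methoxymethylenation of a lactol through its open hydroxy-aldehyde form, with excess ylide serving as base and reagent; the alkene geometry is irrelevant because both isomers hydrolyse to one aldehyde.

Step 3
Reactants: 6 (3R)-7-methoxy-3-methylhepta-1,6-dien-3-ol
Product: 7 (6R)-6-ethenyl-6-methyloxan-2-ol (anomer mixture)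
Conditions: TsOH·H2O (cat.), THF–H2O 4:1, rt
Reagents that add atoms: water, O
Why: Acid-catalysed enol ether hydrolysis, in which C-protonation gives an oxocarbenium ion that water or the tertiary hydroxyl captures much faster than the dilute acid can ionise the tertiary allylic C–O bond.

Step 4
Reactants: 7 (6R)-6-ethenyl-6-methyloxan-2-ol
Product: 8 (6R)-6-ethenyl-6-methyloxan-2-one
Conditions: TEMPO (cat.), PhI(OAc)2, CH2Cl2, rt
Reagents that add atoms: none
Why: Oxoammonium oxidation of a lactol to the lactone, chosen over Cr(VI) reagents because these would cause oxidative transposition of the tertiary allylic alcohol present in the open form.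

Step 5
Reactants: 8 (6R)-6-ethenyl-6-methyloxan-2-one
Product: 10 (6R)-6-ethenyl-3-hydroxy-6-methyloxan-2-one (C3 epimers), via sodium enolate 9 (not isolated)
Conditions: NaHMDS, THF, −78 °C; 2-(benzenesulfonyl)-3-phenyloxaziridine, −78 °C; AcOH quench
Reagents that add atoms: 2-(benzenesulfonyl)-3-phenyloxaziridine, O=S(=O)(c1ccccc1)N1OC1c1ccccc1
Why: Enolate hydroxylation with an N-sulfonyloxaziridine; the new lactone C3 centre (target C1) may form as a mixture because it becomes planar again in step 7.

Step 6
Reactants: 10 (6R)-6-ethenyl-3-hydroxy-6-methyloxan-2-one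
Product: 11 (6R)-3-[(tert-butyldimethylsilyl)oxy]-6-ethenyl-6-methyloxan-2-one (C3 epimers)
Conditions: TBSCl, imidazole, DMF, rt
Reagents that add atoms: tert-butyldimethylsilyl chloride, CC(C)(C)[Si](C)(C)Cl
Why: Routine imidazole-promoted silylation of a secondary alcohol, which masks the α-oxygen as a group that survives enolisation, heating and methyllithium.

Step 7
Reactants: 11 (6R)-3-[(tert-butyldimethylsilyl)oxy]-6-ethenyl-6-methyloxan-2-one
Product: 13 (2R)-5,6-bis[(tert-butyldimethylsilyl)oxy]-2-ethenyl-2-methyl-3,4-dihydro-2H-pyran, via lithium enolate 12 (not isolated)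
Conditions: LDA, THF–DMPU, −78 °C; TBSCl, −78 → 0 °C; pentane/cold aq NaHCO3 work-up, used without chromatography
Reagents that add atoms: tert-butyldimethylsilyl chloride, CC(C)(C)[Si](C)(C)Cl
Why: Kinetic enolisation and O-silylation in a dipolar cosolvent (the first half of the Ireland–Claisen protocol), where the ring fixes the ketene acetal geometry and both C3 epimers give the same compound.

Step 8
Reactants: 13 (2R)-5,6-bis[(tert-butyldimethylsilyl)oxy]-2-ethenyl-2-methyl-3,4-dihydro-2H-pyran
Product: 15 (1R)-1-[(tert-butyldimethylsilyl)oxy]-4-methylcyclohex-3-ene-1-carboxylic acid, via silyl ester 14 (not isolated)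
Conditions: toluene, base-washed glassware, 110 °C; then AcOH–THF–H2O, rt
Reagents that add atoms: none
Why: On heating, the dihydropyran reaches a boat with the vinyl group axial, so that the ketene acetal C=C, the ring oxygen, the quaternary carbon and the vinyl group form a bicyclo[2.2.2]octane-like array; a concerted suprafacial [3,3] shift then forms C1–C6 while C4–O breaks, giving silyl ester 14, which mild hydrolysis converts into 15. The closest known reaction type is the Ireland–Claisen ring contraction of silyl ketene acetals of 6-alkenyl δ-lactones, which can only pass through such boat transition states, and glycolate-type α-silyloxy ketene acetals are established partners in this rearrangement. The cyclohexene closes by sigmatropic ring contraction: four lactone carbons and the two vinyl carbons become the carbocycle, and the O–C(=O) unit is expelled from the ring as the carboxyl group on C1. The only new stereocentre, C1, is controlled by the linalool-derived quaternary carbon, because the tethered vinyl group can reach only the face of planar C1 on which it stands; this turns (R) at the carbinol carbon into (R) at C1 while that carbon becomes the methyl-bearing alkene carbon C4. The step needs complete 1,4-chirality transfer, so the concerted path must outrun ionisation of the tertiary allylic C–O bond, and the non-polar solvent, the acid-free vessel and the two donor groups on the ketene acetal should secure this.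

Step 9
Reactants: 15 (1R)-1-[(tert-butyldimethylsilyl)oxy]-4-methylcyclohex-3-ene-1-carboxylic acid
Product: 17 1-[(1R)-1-[(tert-butyldimethylsilyl)oxy]-4-methylcyclohex-3-en-1-yl]ethan-1-one, via dilithium gem-diolate 16 (not isolated)
Conditions: MeLi (3 equiv), Et2O, 0 °C → rt; inverse quench into cold 1 M HCl
Reagents that add atoms: methyllithium, [Li]C
Why: Addition of methyllithium to the lithium carboxylate stops at a stable dilithium gem-diolate that releases the ketone only in the acidic quench, and C1 carries no hydrogen and cannot epimerise.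

Step 10
Reactants: 17 1-[(1R)-1-[(tert-butyldimethylsilyl)oxy]-4-methylcyclohex-3-en-1-yl]ethan-1-one
Product: 18 1-[(1R)-1-hydroxy-4-methylcyclohex-3-en-1-yl]ethan-1-one
Conditions: 48% aq HF, MeCN, rt
Reagents that add atoms: none
Why: Fluoride-driven desilylation under weakly acidic conditions, safe because the carbinol carbon is flanked by the acetyl group and cannot ionise, and the trisubstituted alkene is inert to dilute HF.

Step 11
Reactants: 18 1-[(1R)-1-hydroxy-4-methylcyclohex-3-en-1-yl]ethan-1-one
Product: 19 1-[(1R,3S,4S)-3-chloro-4-methyl-7-oxabicyclo[2.2.1]heptan-1-yl]ethan-1-one (Cl endo)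
Conditions: NCS (1.05 equiv), (CF3)2CHOH–CH2Cl2, 0 °C, dark
Reagents that add atoms: N-chlorosuccinimide, O=C1CCC(=O)N1Cl
Why: Transannular chloroetherification of a cyclohex-3-enol, in which the C1 hydroxyl of the boat conformer captures the tertiary end (C4) of the chloronium ion formed on the opposite face, so that anti addition puts oxygen at C4 on the hydroxyl face and chlorine at C5 on the other face, while the weakly basic, non-nucleophilic fluoroalcohol medium disfavours proton loss to allylic chlorides.

Step 12
Reactants: 19 1-[(1R,3S,4S)-3-chloro-4-methyl-7-oxabicyclo[2.2.1]heptan-1-yl]ethan-1-one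
Product: 21 1-[(1R,3S,4S)-4-bromo-3-chloro-1-hydroxy-4-methylcyclohexyl]ethan-1-one, via dibromoboryl ether 20 (not isolated)
Conditions: BBr3 (1.1 equiv), CH2Cl2, −78 → −40 °C; cold sat. aq NaHCO3
Reagents that add atoms: boron tribromide, BrB(Br)Br
Why: Proposed new method: BBr3 binds the bridge oxygen, the C1–O bond cannot ionise next to the acetyl group, and the C4–O bond lengthens with help from the endo C5–Cl bond lying antiperiplanar to it, giving a chlorine-bridged C4 cation whose chlorine-bearing face is blocked; bromide then passes from the O–BBr3 unit on the oxygen face, so C4–Br forms with retention (trans to Cl, cis to the C1 oxygen), whereas an invertive SN2 opening, excluded at this tertiary chlorine-flanked carbon, would give the wrong epimer; the closest known reaction types are the BBr3 or HBr cleavage of 7-oxabicyclo[2.2.1]heptanes and cineole-type tertiary ethers and the retentive substitution of trans-β-halo alcohols through halonium ions, and low temperature is needed to keep kinetic control.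

Step 13
Reactants: 21 1-[(1R,3S,4S)-4-bromo-3-chloro-1-hydroxy-4-methylcyclohexyl]ethan-1-one
Product: 22 1-[(1R,3S,4S)-4-bromo-3-chloro-4-methyl-1-(triethylsilyloxy)cyclohexyl]ethan-1-one
Conditions: TESOTf, 2,6-lutidine, CH2Cl2, −78 → 0 °C
Reagents that add atoms: triethylsilyl triflate, CC[Si](CC)(CC)OS(=O)(=O)C(F)(F)F
Why: Silylation of a hindered tertiary alcohol with a silyl triflate and a hindered pyridine base, which masks the hydroxyl for the boron aldol without offering a base strong enough to eliminate the tertiary bromide.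

Step 14
Reactants: 22 1-[(1R,3S,4S)-4-bromo-3-chloro-4-methyl-1-(triethylsilyloxy)cyclohexyl]ethan-1-one; 23 3-methylbut-2-enal
Product: 26 (3S)-1-[(1R,3S,4S)-4-bromo-3-chloro-4-methyl-1-(triethylsilyloxy)cyclohexyl]-3-hydroxy-5-methylhex-4-en-1-one, via enol borinate 24 (not isolated), via boron aldolate 25 (not isolated)
Conditions: (+)-Ipc2BCl, Et3N, Et2O, 0 °C; 23, −78 → −20 °C; MeOH, pH 7 buffer, 30% H2O2, 0 °C
Reagents that add atoms: none
Why: Boron-mediated aldol addition of a methyl ketone, in which the chloroborane and triethylamine enolise the only enolisable side too mildly to touch the halides, the enal reacts 1,2 through a cyclic boron transition state, and C9 is set by reagent control from the isopinocampheyl ligands, the (+)-reagent steering attack to the aldehyde face that gives the (S)-carbinol.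

Step 15
Reactants: 26 (3S)-1-[(1R,3S,4S)-4-bromo-3-chloro-4-methyl-1-(triethylsilyloxy)cyclohexyl]-3-hydroxy-5-methylhex-4-en-1-one
Product: 27 (3S)-1-[(1R,3S,4S)-4-bromo-3-chloro-4-methyl-1-(triethylsilyloxy)cyclohexyl]-5-methyl-3-(triethylsilyloxy)hex-4-en-1-one
Conditions: TESCl, imidazole, CH2Cl2, 0 °C → rt
Reagents that add atoms: triethylsilyl chloride, CC[Si](Cl)(CC)CC
Why: Routine imidazole-promoted silylation of the secondary allylic alcohol, needed because a free β-hydroxy ketone would quench the titanium carbene and could undergo retro-aldol cleavage.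

Step 16
Reactants: 27 (3S)-1-[(1R,3S,4S)-4-bromo-3-chloro-4-methyl-1-(triethylsilyloxy)cyclohexyl]-5-methyl-3-(triethylsilyloxy)hex-4-en-1-one
Product: 28 bis(triethylsilyl) ether of the target
Conditions: Tebbe reagent (toluene solution), pyridine, THF, −40 → 0 °C; Na2SO4·10H2O quench
Reagents that add atoms: Tebbe reagent, C[Al-]1(C)C[Ti](C2C=CC=C2)(C2C=CC=C2)[Cl+]1
Why: Tebbe methylenation, in which pyridine frees titanocene methylidene and ties up the dimethylaluminium chloride, and the non-basic carbene converts the hindered enolisable ketone through an oxatitanacyclobutane without the β-elimination, loss of HBr or reduction of the vicinal dihalide that basic ylides or zinc-based reagents would cause.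

Step 17
Reactants: 28 bis(triethylsilyl) ether of the target
Product: 29 (1R,3S,4S)-4-bromo-3-chloro-1-[(4S)-4-hydroxy-6-methylhepta-1,5-dien-2-yl]-4-methylcyclohexan-1-ol (target)
Conditions: HF·pyridine, pyridine, THF, 0 °C → rt
Reagents that add atoms: none
Why: Fluoride-driven cleavage of both triethylsilyl ethers with pyridine-buffered HF, a medium neither basic enough for E2 loss of HBr nor acidic enough to ionise the two allylic carbinols, so all four stereocentres pass unchanged into the target.

## Compound list

1 | (R)-linalool, (3R)-3,7-dimethylocta-1,6-dien-3-ol | C=C[C@](C)(O)CCC=C(C)C | starting material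
2 | 3-[(3R)-3-hydroxy-3-methylpent-4-en-1-yl]-5,5-dimethyl-1,2,4-trioxolane | C=C[C@](C)(O)CCC1OOC(C)(C)O1 | intermediate
3 | (5R)-5-ethenyl-5-methyloxolan-2-ol | C=C[C@@]1(C)CCC(O)O1 | intermediate
4 | (methoxymethyl)triphenylphosphonium chloride | COC[P+](c1ccccc1)(c1ccccc1)c1ccccc1.[Cl-] | starting material
5 | (methoxymethylidene)triphenylphosphorane | COC=P(c1ccccc1)(c1ccccc1)c1ccccc1 | intermediate
6 | (3R)-7-methoxy-3-methylhepta-1,6-dien-3-ol (E/Z) | C=C[C@](C)(O)CCC=COC | intermediate
7 | (6R)-6-ethenyl-6-methyloxan-2-ol | C=C[C@@]1(C)CCCC(O)O1 | intermediate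
8 | (6R)-6-ethenyl-6-methyloxan-2-one | C=C[C@@]1(C)CCCC(=O)O1 | intermediate
9 | sodium enolate of 8 | C=C[C@@]1(C)CCC=C([O-])O1.[Na+] | intermediate
10 | (6R)-6-ethenyl-3-hydroxy-6-methyloxan-2-one (C3 epimers) | C=C[C@@]1(C)CCC(O)C(=O)O1 | intermediate
11 | (6R)-3-[(tert-butyldimethylsilyl)oxy]-6-ethenyl-6-methyloxan-2-one (C3 epimers) | C=C[C@@]1(C)CCC(O[Si](C)(C)C(C)(C)C)C(=O)O1 | intermediate
12 | lithium enolate of 11 | C=C[C@@]1(C)CCC(O[Si](C)(C)C(C)(C)C)=C([O-])O1.[Li+] | intermediate
13 | (2R)-5,6-bis[(tert-butyldimethylsilyl)oxy]-2-ethenyl-2-methyl-3,4-dihydro-2H-pyran | C=C[C@@]1(C)CCC(O[Si](C)(C)C(C)(C)C)=C(O[Si](C)(C)C(C)(C)C)O1 | intermediate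
14 | tert-butyldimethylsilyl (1R)-1-[(tert-butyldimethylsilyl)oxy]-4-methylcyclohex-3-ene-1-carboxylate | CC(C)(C)[Si](C)(C)OC(=O)[C@@]1(O[Si](C)(C)C(C)(C)C)CCC(C)=CC1 | intermediate
15 | (1R)-1-[(tert-butyldimethylsilyl)oxy]-4-methylcyclohex-3-ene-1-carboxylic acid | OC(=O)[C@@]1(O[Si](C)(C)C(C)(C)C)CCC(C)=CC1 | intermediate
16 | dilithium 1-[(1R)-1-[(tert-butyldimethylsilyl)oxy]-4-methylcyclohex-3-en-1-yl]ethane-1,1-diolate | CC([O-])([O-])[C@@]1(O[Si](C)(C)C(C)(C)C)CCC(C)=CC1.[Li+].[Li+] | intermediate
17 | 1-[(1R)-1-[(tert-butyldimethylsilyl)oxy]-4-methylcyclohex-3-en-1-yl]ethan-1-one | CC(=O)[C@@]1(O[Si](C)(C)C(C)(C)C)CCC(C)=CC1 | intermediate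
18 | 1-[(1R)-1-hydroxy-4-methylcyclohex-3-en-1-yl]ethan-1-one | CC(=O)[C@@]1(O)CCC(C)=CC1 | intermediate
19 | 1-[(1R,3S,4S)-3-chloro-4-methyl-7-oxabicyclo[2.2.1]heptan-1-yl]ethan-1-one (Cl endo, anti to the oxygen bridge) | CC(=O)[C@]12CC[C@](C)(O1)[C@@H](Cl)C2 | intermediate
20 | dibromoboryl ether of 21 | CC(=O)[C@@]1(OB(Br)Br)CC[C@](C)(Br)[C@@H](Cl)C1 | intermediate
21 | 1-[(1R,3S,4S)-4-bromo-3-chloro-1-hydroxy-4-methylcyclohexyl]ethan-1-one | CC(=O)[C@@]1(O)CC[C@](C)(Br)[C@@H](Cl)C1 | intermediate
22 | 1-[(1R,3S,4S)-4-bromo-3-chloro-4-methyl-1-(triethylsilyloxy)cyclohexyl]ethan-1-one | CC(=O)[C@@]1(O[Si](CC)(CC)CC)CC[C@](C)(Br)[C@@H](Cl)C1 | intermediate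
23 | 3-methylbut-2-enal | CC(C)=CC=O | starting material
24 | enol diisopinocampheylborinate of 22 | C=C(OB([C@H]1C[C@H]2C[C@@H]([C@@H]1C)C2(C)C)[C@H]1C[C@H]2C[C@@H]([C@@H]1C)C2(C)C)[C@@]1(O[Si](CC)(CC)CC)CC[C@](C)(Br)[C@@H](Cl)C1 | intermediate
25 | diisopinocampheylboron aldolate of 26 | O=C(C[C@H](OB([C@H]1C[C@H]2C[C@@H]([C@@H]1C)C2(C)C)[C@H]1C[C@H]2C[C@@H]([C@@H]1C)C2(C)C)C=C(C)C)[C@@]1(O[Si](CC)(CC)CC)CC[C@](C)(Br)[C@@H](Cl)C1 | intermediate
26 | (3S)-1-[(1R,3S,4S)-4-bromo-3-chloro-4-methyl-1-(triethylsilyloxy)cyclohexyl]-3-hydroxy-5-methylhex-4-en-1-one | O=C(C[C@H](O)C=C(C)C)[C@@]1(O[Si](CC)(CC)CC)CC[C@](C)(Br)[C@@H](Cl)C1 | intermediate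
27 | (3S)-1-[(1R,3S,4S)-4-bromo-3-chloro-4-methyl-1-(triethylsilyloxy)cyclohexyl]-5-methyl-3-(triethylsilyloxy)hex-4-en-1-one | O=C(C[C@H](O[Si](CC)(CC)CC)C=C(C)C)[C@@]1(O[Si](CC)(CC)CC)CC[C@](C)(Br)[C@@H](Cl)C1 | intermediate
28 | bis(triethylsilyl) ether of the target (1R,3S,4S ring, 4S chain) | C=C(C[C@H](O[Si](CC)(CC)CC)C=C(C)C)[C@@]1(O[Si](CC)(CC)CC)CC[C@](C)(Br)[C@@H](Cl)C1 | intermediate
29 | (1R,3S,4S)-4-bromo-3-chloro-1-[(4S)-4-hydroxy-6-methylhepta-1,5-dien-2-yl]-4-methylcyclohexan-1-ol | C=C(C[C@H](O)C=C(C)C)[C@@]1(O)CC[C@](C)(Br)[C@@H](Cl)C1 | target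

## Step count and risks

Total step count: 17. Longest linear sequence: 17 steps (1 → 29). Compounds 4 and 23 enter as purchased.

### Step 12 (labelled step)

The C4 cation may lose a proton instead of taking up bromide. Bromide may also enter on the chlorine-bearing face, or the tertiary bromide may equilibrate at C4 under the Lewis acid.

The fallback sets out from 19 and comes back at 21. It splits the event into two known reactions.
- Compound 19 is opened with TMSOTf and 2,6-lutidine in CH2Cl2, the E1-type cleavage used for tert-alkyl ethers. Here the alkene stays in the molecule, giving 1-[(1R,3S)-3-chloro-4-methylidene-1-(trimethylsilyloxy)cyclohexyl]ethan-1-one F1. Any endocyclic alkene isomer converges in the next operation.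
- Anhydrous HBr in CH2Cl2 at low temperature then adds in the Markovnikov sense, as it does to methallyl chloride-type alkenes. Bromide enters anti to the allylic chlorine, and the same acid removes the trimethylsilyl ether to give 21.

### Step 11

The chloronium ion may lose a proton (allylic chlorination with alkene shift). Cl+ may also attack the hydroxyl-bearing face, from which the ether cannot close by anti addition.

The fallback sets out from 18 and comes back at 19. It fixes the face with oxygen and brings chlorine in as a nucleophile.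
- Hydroxyl-directed epoxidation (VO(acac)2, t-BuOOH, CH2Cl2, 0 °C) should give the cis-epoxy alcohol 1-[(1R,3R,6S)-3-hydroxy-6-methyl-7-oxabicyclo[4.1.0]heptan-3-yl]ethan-1-one F2.
- Li2CuCl4 in THF opens F2 at the less substituted C5 with inversion. The near-neutral conditions avoid acid-induced attack of the C1 hydroxyl. The product is 1-[(1R,3S,4S)-3-chloro-1,4-dihydroxy-4-methylcyclohexyl]ethan-1-one F3.
- Catalytic camphorsulfonic acid in CH2Cl2 closes the cis-1,4-diol by loss of the C4 hydroxyl, a terpin-to-cineole type cyclodehydration, to give 19.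

### Step 8

The tertiary allylic C–O bond may ionise, or the ketene acetal may hydrolyse, before the boat array is reached. Either process would erode the chirality transfer or lead to elimination.

The fallback sets out from 11 and comes back at 17. It uses a more robust enol ether in place of the ketene acetal.
- KHMDS and diphenyl chlorophosphate (THF–DMPU, −78 °C) give the ketene acetal phosphate (6R)-3-[(tert-butyldimethylsilyl)oxy]-6-ethenyl-6-methyl-5,6-dihydro-4H-pyran-2-yl diphenyl phosphate F4.
- Negishi coupling with MeZnCl (Pd(PPh3)4, THF) gives (2R)-5-[(tert-butyldimethylsilyl)oxy]-2-ethenyl-2,6-dimethyl-3,4-dihydro-2H-pyran F5.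
- The thermal aliphatic Claisen rearrangement known for 2-vinyl-3,4-dihydro-2H-pyrans (sealed tube, xylene, about 180 °C) passes through the same boat array. It delivers methyl ketone 17 directly, with the same sense of chirality transfer.

## Further compounds

F1 | step 12 | 1-[(1R,3S)-3-chloro-4-methylidene-1-(trimethylsilyloxy)cyclohexyl]ethan-1-one | CC(=O)[C@@]1(O[Si](C)(C)C)CCC(=C)[C@@H](Cl)C1
F2 | step 11 | 1-[(1R,3R,6S)-3-hydroxy-6-methyl-7-oxabicyclo[4.1.0]heptan-3-yl]ethan-1-one | CC(=O)[C@@]1(O)CC[C@]2(C)O[C@@H]2C1
F3 | step 11 | 1-[(1R,3S,4S)-3-chloro-1,4-dihydroxy-4-methylcyclohexyl]ethan-1-one | CC(=O)[C@@]1(O)CC[C@](C)(O)[C@@H](Cl)C1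
F4 | step 8 | (6R)-3-[(tert-butyldimethylsilyl)oxy]-6-ethenyl-6-methyl-5,6-dihydro-4H-pyran-2-yl diphenyl phosphate | C=C[C@@]1(C)CCC(O[Si](C)(C)C(C)(C)C)=C(OP(=O)(Oc2ccccc2)Oc2ccccc2)O1
F5 | step 8 | (2R)-5-[(tert-butyldimethylsilyl)oxy]-2-ethenyl-2,6-dimethyl-3,4-dihydro-2H-pyran | C=C[C@@]1(C)CCC(O[Si](C)(C)C(C)(C)C)=C(C)O1
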